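## Retrosynthetic overview

1. The acid comes from its methyl ester; the 1,2-dioxane is the last ring formed, by a 6-exo intramolecular peroxy-Michael (oxa-Michael) addition of a C6 hydroperoxide onto an (E)-enoate, which sets C3.
2. The hydroperoxide comes from SN2 inversion of an erythro oxolanyl carbinol triflate with 2-methoxyprop-2-yl hydroperoxide; the enoate comes from a lactol Wittig reaction.
3. The oxolane ring is formed first: Cu-catalysed opening of the terminal epoxide of a C9 bis-epoxide by the C13 trienyl Grignard reagent (fragment union) triggers a 5-exo epoxy-alcohol cyclisation.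
4. The bis-epoxide comes from Shi epoxidation of an (E)-alkene, made by Julia–Kocienski coupling of (S)-4,5-epoxypentanal with a tetrazolyl sulfone acetal.
5. The trienyl bromide comes from a Z-selective Wittig reaction of a hydroxyhexyl ylide with (E)-hepta-2,6-dienal.

Assumption: the acetal carbon of 21 and 22 (not a stereocentre of the target) is carried as an anomeric mixture; selectivities quoted are expectations from close precedent, not measured values.

## Route

Step 1
Reactants: 1 pent-4-enal; 2 (triphenylphosphoranylidene)acetaldehyde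
Product: 3 (2E)-hepta-2,6-dienal
Conditions: toluene, 80 °C, 16 h (1.3 equiv of 1)
Reagents that add atoms: none
Why: Wittig olefination with a formyl-stabilised ylide gives the E-enal, and the excess of 1 suppresses a second homologation.

Step 2
Reactants: 4 6-bromohexan-1-ol
Product: 5 (6-hydroxyhexyl)triphenylphosphonium bromide
Conditions: PPh3, MeCN, reflux, 24 h
Reagents that add atoms: triphenylphosphine, c1ccc(cc1)P(c1ccccc1)c1ccccc1
Why: SN2 quaternisation of the primary bromide by the phosphine gives the phosphonium salt without protecting the alcohol.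

Step 3
Reactants: 5 (6-hydroxyhexyl)triphenylphosphonium bromide; 3 (2E)-hepta-2,6-dienal
Product: 7 (6Z,8E)-trideca-6,8,12-trien-1-ol, via phosphonium ylide 6 (not isolated)
Conditions: NaN(SiMe3)2 (2.1 equiv), THF, 0 °C; then 3, −78 °C → rt; H2O quench
Reagents that add atoms: none
Why: A Z-selective Wittig reaction of a salt-free non-stabilised ylide with the E-enal forms the new alkene cis (expected ≥ 9:1) through the kinetic cis-oxaphosphetane, and the existing E-alkene is untouched.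

Step 4
Reactants: 7 (6Z,8E)-trideca-6,8,12-trien-1-ol
Product: 8 (5E,7Z)-13-bromotrideca-1,5,7-triene
Conditions: CBr4, PPh3, CH2Cl2, 0 °C
Reagents that add atoms: carbon tetrabromide, BrC(Br)(Br)Br
Why: The Appel reaction converts the primary alcohol into the bromide under neutral conditions that do not isomerise the (Z,E)-diene.

Step 5
Reactants: 9 4-chloro-1,1-dimethoxybutane
Product: 10 5-[(4,4-dimethoxybutyl)sulfanyl]-1-phenyl-1H-tetrazole
Conditions: 1-phenyl-1H-tetrazole-5-thiol, K2CO3, NaI (10 mol%), DMF, 60 °C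
Reagents that add atoms: 1-phenyl-1H-tetrazole-5-thiol, SC1=NN=NN1c1ccccc1
Why: S-alkylation (SN2, iodide-catalysed) of the thiolate by the primary chloride leaves the acetal untouched under basic conditions.

Step 6
Reactants: 10 5-[(4,4-dimethoxybutyl)sulfanyl]-1-phenyl-1H-tetrazole
Product: 11 5-[(4,4-dimethoxybutyl)sulfonyl]-1-phenyl-1H-tetrazole
Conditions: mCPBA (2.5 equiv), NaHCO3, CH2Cl2, 0 °C → rt
Reagents that add atoms: mCPBA, OOC(=O)c1cccc(Cl)c1
Why: Buffered peracid oxidation of the sulfide to the sulfone keeps the acid-labile dimethyl acetal intact.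

Step 7
Reactants: 12 (2S)-2-(but-3-en-1-yl)oxirane
Product: 14 3-[(2S)-oxiran-2-yl]propanal, via ozonide 13 (not isolated)
Conditions: O3, CH2Cl2, −78 °C; then PPh3, −78 °C → rt; used as a solution
Reagents that add atoms: ozone, [O-][O+]=O
Why: Ozonolysis with reductive work-up cleaves the terminal alkene to the aldehyde without touching the epoxide or its stereocentre, which later becomes C5 of the oxolane.

Step 8
Reactants: 11 5-[(4,4-dimethoxybutyl)sulfonyl]-1-phenyl-1H-tetrazole; 14 3-[(2S)-oxiran-2-yl]propanal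
Product: 16 (2S)-2-[(3E)-7,7-dimethoxyhept-3-en-1-yl]oxirane, via potassiated sulfone 15 (not isolated)
Conditions: KN(SiMe3)2, DME, −60 °C, 20 min; then 14, −60 °C → rt
Reagents that add atoms: none
Why: Julia–Kocienski olefination of a phenyltetrazolyl sulfone with an unbranched aldehyde under potassium/DME conditions gives the E-alkene (expected ≥ 10:1), and the epoxide survives at low temperature.

Step 9
Reactants: 16 (2S)-2-[(3E)-7,7-dimethoxyhept-3-en-1-yl]oxirane
Product: 17 (2R,3R)-2-(3,3-dimethoxypropyl)-3-{2-[(2S)-oxiran-2-yl]ethyl}oxirane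
Conditions: D-fructose-derived Shi ketone (30 mol%), Oxone (2KHSO5·KHSO4·K2SO4), K2CO3, Bu4NHSO4, MeCN/CH2(OMe)2, aq. Na2B4O7 buffer (pH 10.5), 0 °C
Reagents that add atoms: potassium peroxymonosulfate (active component of Oxone), [K+].[O-]S(=O)(=O)OO
Why: Shi asymmetric epoxidation through the spiro dioxirane transition state delivers the (R,R)-epoxide from the trans-disubstituted alkene under reagent control, at a pH that spares the acetal and the terminal epoxide.

Step 10
Reactants: 8 (5E,7Z)-13-bromotrideca-1,5,7-triene; 17 (2R,3R)-2-(3,3-dimethoxypropyl)-3-{2-[(2S)-oxiran-2-yl]ethyl}oxirane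
Product: 21 (2S,5R)-2-[(2R)-5-methoxyoxolan-2-yl]-5-[(7Z,9E)-tetradeca-7,9,13-trien-1-yl]oxolane, via trienylmagnesium bromide 18 (not isolated), via hydroxy epoxide 19 (not isolated), via oxolanyl carbinol 20 (not isolated)
Conditions: 8, Mg, THF, 40 °C; then 17, CuI (10 mol%), THF, −40 → −20 °C; aqueous work-up; crude, CSA (10 mol%), CH2Cl2, 0 °C → rt
Reagents that add atoms: none
Why: Copper-catalysed Grignard opening at the CH2 of the terminal epoxide retains that stereocentre, and acid-catalysed 5-exo epoxy-alcohol cyclisation then inverts the attacked epoxide carbon and retains the other, giving the trans-2,5-oxolane with an erythro carbinol that is trapped by the acetal as the cyclic methyl acetal.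

Step 11
Reactants: 21 (2S,5R)-2-[(2R)-5-methoxyoxolan-2-yl]-5-[(7Z,9E)-tetradeca-7,9,13-trien-1-yl]oxolane
Product: 22 (5R)-5-[(2S,5R)-5-[(7Z,9E)-tetradeca-7,9,13-trien-1-yl]oxolan-2-yl]oxolan-2-ol
Conditions: AcOH/H2O/THF (3:1:1), 40 °C
Reagents that add atoms: water, O
Why: Mild acid hydrolysis of the cyclic methyl acetal (and of any residual open-chain 20) converges on the lactol without affecting the triene or the oxolane.

Step 12
Reactants: 22 (5R)-5-[(2S,5R)-5-[(7Z,9E)-tetradeca-7,9,13-trien-1-yl]oxolan-2-yl]oxolan-2-ol; 23 methyl (triphenylphosphoranylidene)acetate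
Product: 24 methyl (2E,6R)-6-hydroxy-6-[(2S,5R)-5-[(7Z,9E)-tetradeca-7,9,13-trien-1-yl]oxolan-2-yl]hex-2-enoate
Conditions: toluene, 70 °C, 6 h
Reagents that add atoms: none
Why: A Wittig reaction of the stabilised ylide with the open hydroxy-aldehyde tautomer gives the E-enoate under neutral conditions, which keeps the freed secondary alcohol from adding back in an oxa-Michael sense.

Step 13
Reactants: 25 2,3-dimethylbut-2-ene
Product: 27 2-hydroperoxy-2-methoxypropane, via acetone O-oxide 26 (not isolated)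
Conditions: O3, CH2Cl2/MeOH (4:1), −78 °C; cold concentration behind a shield
Reagents that add atoms: ozone, [O-][O+]=O; methanol, CO
Why: Ozonolysis in methanol traps the carbonyl oxide as the hydroperoxy ketal, a monoprotected hydrogen peroxide that alkylates only once.

Step 14
Reactants: 24 methyl (2E,6R)-6-hydroxy-6-[(2S,5R)-5-[(7Z,9E)-tetradeca-7,9,13-trien-1-yl]oxolan-2-yl]hex-2-enoate; 27 2-hydroperoxy-2-methoxypropane
Product: 30 methyl (2E,6S)-6-[(2-methoxypropan-2-yl)peroxy]-6-[(2S,5R)-5-[(7Z,9E)-tetradeca-7,9,13-trien-1-yl]oxolan-2-yl]hex-2-enoate, via secondary triflate 28 (not isolated), via potassium peroxide 29 (not isolated)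
Conditions: 24, Tf2O (1.1 equiv), 2,6-lutidine, CH2Cl2, −78 °C; then 27 (3 equiv)/KOtBu (2.8 equiv)/18-crown-6 premixed in THF at 0 °C, −78 → 0 °C
Reagents that add atoms: none
Why: SN2 displacement of the triflate by the weakly basic α-effect peroxide anion inverts C6 from R to S, giving the threo relationship of the target; the excess hydroperoxide leaves no free tert-butoxide to attack the enoate.

Step 15
Reactants: 30 methyl (2E,6S)-6-[(2-methoxypropan-2-yl)peroxy]-6-[(2S,5R)-5-[(7Z,9E)-tetradeca-7,9,13-trien-1-yl]oxolan-2-yl]hex-2-enoate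
Product: 31 methyl (2E,6S)-6-hydroperoxy-6-[(2S,5R)-5-[(7Z,9E)-tetradeca-7,9,13-trien-1-yl]oxolan-2-yl]hex-2-enoate
Conditions: AcOH/THF/H2O (4:2:1), rt
Reagents that add atoms: none
Why: Acid hydrolysis of the peroxyketal releases the secondary hydroperoxide without breaking the C–O bond at C6, and the hydroperoxy enoate does not cyclise under acid.

Step 16
Reactants: 31 methyl (2E,6S)-6-hydroperoxy-6-[(2S,5R)-5-[(7Z,9E)-tetradeca-7,9,13-trien-1-yl]oxolan-2-yl]hex-2-enoate
Product: 32 methyl 2-[(3S,6S)-6-[(2S,5R)-5-[(7Z,9E)-tetradeca-7,9,13-trien-1-yl]oxolan-2-yl]-1,2-dioxan-3-yl]acetate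
Conditions: Et2NH (0.5 equiv), CF3CH2OH, rt, 24 h; chromatographic removal of the minor cis isomer
Reagents that add atoms: none
Why: The intramolecular 6-exo-trig peroxy-Michael (oxa-Michael) addition closes the 1,2-dioxane; C3 is expected to form mainly as the 3,6-trans isomer through a chair with both substituents equatorial, which is also the thermodynamic isomer, while the protic fluorinated solvent protonates the enolate before it can collapse onto the O–O bond.

Step 17
Reactants: 32 methyl 2-[(3S,6S)-6-[(2S,5R)-5-[(7Z,9E)-tetradeca-7,9,13-trien-1-yl]oxolan-2-yl]-1,2-dioxan-3-yl]acetate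
Product: 33 2-[(3S,6S)-6-[(2S,5R)-5-[(7Z,9E)-tetradeca-7,9,13-trien-1-yl]oxolan-2-yl]-1,2-dioxan-3-yl]acetic acid
Conditions: LiOH·H2O, THF/H2O (3:1), 0 °C; then 1 M HCl to pH 3
Reagents that add atoms: lithium hydroxide, [Li+].[OH-]
Why: Cold saponification of the methyl ester gives the acid without touching the dialkyl peroxide or any stereocentre.

## Compound list

1 | pent-4-enal | C=CCCC=O | starting material
2 | (triphenylphosphoranylidene)acetaldehyde | O=CC=P(c1ccccc1)(c1ccccc1)c1ccccc1 | starting material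
3 | (2E)-hepta-2,6-dienal | C=CCC/C=C/C=O | intermediate
4 | 6-bromohexan-1-ol | OCCCCCCBr | starting material
5 | (6-hydroxyhexyl)triphenylphosphonium bromide | OCCCCCC[P+](c1ccccc1)(c1ccccc1)c1ccccc1.[Br-] | intermediate
6 | sodium 6-(triphenylphosphoranylidene)hexan-1-olate (phosphonium ylide) | [Na+].[O-]CCCCCC=P(c1ccccc1)(c1ccccc1)c1ccccc1 | intermediate (not isolated)
7 | (6Z,8E)-trideca-6,8,12-trien-1-ol | C=CCC/C=C/C=C\CCCCCO | intermediate
8 | (5E,7Z)-13-bromotrideca-1,5,7-triene | C=CCC/C=C/C=C\CCCCCBr | intermediate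
9 | 4-chloro-1,1-dimethoxybutane | COC(OC)CCCCl | starting material
10 | 5-[(4,4-dimethoxybutyl)sulfanyl]-1-phenyl-1H-tetrazole | COC(OC)CCCSC1=NN=NN1c1ccccc1 | intermediate
11 | 5-[(4,4-dimethoxybutyl)sulfonyl]-1-phenyl-1H-tetrazole | COC(OC)CCCS(=O)(=O)C1=NN=NN1c1ccccc1 | intermediate
12 | (2S)-2-(but-3-en-1-yl)oxirane | C=CCC[C@H]1CO1 | starting material
13 | 3-{2-[(2S)-oxiran-2-yl]ethyl}-1,2,4-trioxolane (ozonide) | C1OC(CC[C@H]2CO2)OO1 | intermediate (not isolated)
14 | 3-[(2S)-oxiran-2-yl]propanal | O=CCC[C@H]1CO1 | intermediate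
15 | potassium salt of the α-sulfonyl carbanion of 11 (potassiated sulfone) | [K+].COC(OC)CC[CH-]S(=O)(=O)C1=NN=NN1c1ccccc1 | intermediate (not isolated)
16 | (2S)-2-[(3E)-7,7-dimethoxyhept-3-en-1-yl]oxirane | COC(OC)CC/C=C/CC[C@H]1CO1 | intermediate
17 | (2R,3R)-2-(3,3-dimethoxypropyl)-3-{2-[(2S)-oxiran-2-yl]ethyl}oxirane | COC(OC)CC[C@H]1O[C@@H]1CC[C@H]1CO1 | intermediate
18 | [(6Z,8E)-trideca-6,8,12-trien-1-yl]magnesium bromide | C=CCC/C=C/C=C\CCCCC[Mg]Br | intermediate (not isolated)
19 | (3R,10Z,12E)-1-[(2R,3R)-3-(3,3-dimethoxypropyl)oxiran-2-yl]heptadeca-10,12,16-trien-3-ol | C=CCC/C=C/C=C\CCCCCC[C@@H](O)CC[C@H]1O[C@@H]1CCC(OC)OC | intermediate (not isolated)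
20 | (1R)-4,4-dimethoxy-1-[(2S,5R)-5-[(7Z,9E)-tetradeca-7,9,13-trien-1-yl]oxolan-2-yl]butan-1-ol | C=CCC/C=C/C=C\CCCCCC[C@@H]1CC[C@@H]([C@H](O)CCC(OC)OC)O1 | intermediate (not isolated)
21 | (2S,5R)-2-[(2R)-5-methoxyoxolan-2-yl]-5-[(7Z,9E)-tetradeca-7,9,13-trien-1-yl]oxolane (anomeric mixture) | C=CCC/C=C/C=C\CCCCCC[C@@H]1CC[C@@H]([C@H]2CCC(OC)O2)O1 | intermediate
22 | (5R)-5-[(2S,5R)-5-[(7Z,9E)-tetradeca-7,9,13-trien-1-yl]oxolan-2-yl]oxolan-2-ol (anomeric mixture) | C=CCC/C=C/C=C\CCCCCC[C@@H]1CC[C@@H]([C@H]2CCC(O)O2)O1 | intermediate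
23 | methyl (triphenylphosphoranylidene)acetate | COC(=O)C=P(c1ccccc1)(c1ccccc1)c1ccccc1 | starting material
24 | methyl (2E,6R)-6-hydroxy-6-[(2S,5R)-5-[(7Z,9E)-tetradeca-7,9,13-trien-1-yl]oxolan-2-yl]hex-2-enoate | C=CCC/C=C/C=C\CCCCCC[C@@H]1CC[C@@H]([C@H](O)CC/C=C/C(=O)OC)O1 | intermediate
25 | 2,3-dimethylbut-2-ene | CC(C)=C(C)C | starting material
26 | propan-2-one O-oxide (acetone O-oxide) | CC(C)=[O+][O-] | intermediate (not isolated)
27 | 2-hydroperoxy-2-methoxypropane | COC(C)(C)OO | intermediate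
28 | methyl (2E,6R)-6-[(2S,5R)-5-[(7Z,9E)-tetradeca-7,9,13-trien-1-yl]oxolan-2-yl]-6-{[(trifluoromethyl)sulfonyl]oxy}hex-2-enoate | C=CCC/C=C/C=C\CCCCCC[C@@H]1CC[C@@H]([C@H](OS(=O)(=O)C(F)(F)F)CC/C=C/C(=O)OC)O1 | intermediate (not isolated)
29 | potassium 2-methoxypropan-2-yl peroxide | [K+].[O-]OC(C)(C)OC | intermediate (not isolated)
30 | methyl (2E,6S)-6-[(2-methoxypropan-2-yl)peroxy]-6-[(2S,5R)-5-[(7Z,9E)-tetradeca-7,9,13-trien-1-yl]oxolan-2-yl]hex-2-enoate | C=CCC/C=C/C=C\CCCCCC[C@@H]1CC[C@@H]([C@@H](OOC(C)(C)OC)CC/C=C/C(=O)OC)O1 | intermediate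
31 | methyl (2E,6S)-6-hydroperoxy-6-[(2S,5R)-5-[(7Z,9E)-tetradeca-7,9,13-trien-1-yl]oxolan-2-yl]hex-2-enoate | C=CCC/C=C/C=C\CCCCCC[C@@H]1CC[C@@H]([C@@H](OO)CC/C=C/C(=O)OC)O1 | intermediate
32 | methyl 2-[(3S,6S)-6-[(2S,5R)-5-[(7Z,9E)-tetradeca-7,9,13-trien-1-yl]oxolan-2-yl]-1,2-dioxan-3-yl]acetate | C=CCC/C=C/C=C\CCCCCC[C@@H]1CC[C@@H]([C@@H]2CC[C@@H](CC(=O)OC)OO2)O1 | intermediate
33 | 2-[(3S,6S)-6-[(2S,5R)-5-[(7Z,9E)-tetradeca-7,9,13-trien-1-yl]oxolan-2-yl]-1,2-dioxan-3-yl]acetic acid | C=CCC/C=C/C=C\CCCCCC[C@@H]1CC[C@@H]([C@@H]2CC[C@@H](CC(=O)O)OO2)O1 | target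

## Step count and risks

Total step count: 17.
Longest linear sequence: 11 steps (from 9: steps 5, 6, 8, 9, 10, 11, 12, 14, 15, 16, 17). The lines from 12 and from 1 are 10 steps each.

**Step 14 (most likely to fail).** The SN2 takes place at a secondary carbon next to the ring oxygen, where elimination or oxonium participation can compete, and the enoate is exposed to a peroxide anion. The fallback installs the peroxide before the enoate exists, so forcing conditions can be used; it sets out from 22 and comes back at 30. Reduce 22 with NaBH4 (MeOH, 0 °C) to the diol (1R)-1-[(2S,5R)-5-[(7Z,9E)-tetradeca-7,9,13-trien-1-yl]oxolan-2-yl]butane-1,4-diol F1. Silylate the primary hydroxyl (TBSCl, imidazole, CH2Cl2, −20 °C) to the mono-silyl ether F2. Convert it (Tf2O, 2,6-lutidine, −78 °C) into the secondary triflate F3 and displace with a large excess of 29 in THF/DMF to give, with inversion, the peroxyketal silyl ether F4. Remove the silyl group with Bu4NF (THF, 0 °C) to the peroxyketal alcohol F5, oxidise with Dess–Martin periodinane/NaHCO3 to the peroxyketal aldehyde F6, and olefinate with 23 (CH2Cl2, rt) to reach 30.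

**Step 16.** The closure may give a poor trans:cis ratio, and the peroxy enolate can be diverted by base. The fallback replaces a single selective closure by a closure, separation and retro-Michael recycling loop that corrects C3 after the ring exists; it sets out from 31 and comes back at 32. Drive the cyclisation to completion regardless of ratio (Cs2CO3, CF3CH2OH, 0 °C), and separate the cis-dioxane ester methyl 2-[(3R,6S)-6-[(2S,5R)-5-[(7Z,9E)-tetradeca-7,9,13-trien-1-yl]oxolan-2-yl]-1,2-dioxan-3-yl]acetate F7. Treat F7 in a separate operation with catalytic KOtBu in THF/tBuOH at −20 °C. This re-opens it by E1cB retro-Michael to 31 (as its anion in equilibrium), which re-closes; repeated separation and epimerisation funnels the material into the diequatorial trans isomer 32.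

**Step 10.** One operation has to combine Grignard formation from a polyene bromide, selective opening of the terminal over the internal epoxide, and clean 5-exo closure. The fallback builds the oxolane first and makes the C–C bond afterwards by sp3–sp3 coupling; it sets out from 17 and comes back at 21. Hydrolyse only the terminal epoxide of 17 with water and (salen)Co(OAc), the acetate of the trivalent cobalt complex of N,N'-bis(3,5-di-tert-butylsalicylidene)-trans-cyclohexane-1,2-diamine (catalyst enantiomer as required to open this (S)-epoxide), to give the epoxy diol (2S)-4-[(2R,3R)-3-(3,3-dimethoxypropyl)oxiran-2-yl]butane-1,2-diol F8. CSA in CH2Cl2 then closes the oxolane (5-exo attack of the secondary hydroxyl) and the cyclic methyl acetal, giving the oxolanyl methanol [(2S,5S)-5-[(2R)-5-methoxyoxolan-2-yl]oxolan-2-yl]methanol F9. Tf2O/2,6-lutidine (−78 °C) gives the primary triflate F10, which is coupled with 18 (from 8 and Mg) under Li2CuCl4 catalysis in THF at −30 °C to deliver 21.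

## Further compounds

F1 | step 14 | (1R)-1-[(2S,5R)-5-[(7Z,9E)-tetradeca-7,9,13-trien-1-yl]oxolan-2-yl]butane-1,4-diol | C=CCC/C=C/C=C\CCCCCC[C@@H]1CC[C@@H]([C@H](O)CCCO)O1
F2 | step 14 | (1R)-4-[(tert-butyldimethylsilyl)oxy]-1-[(2S,5R)-5-[(7Z,9E)-tetradeca-7,9,13-trien-1-yl]oxolan-2-yl]butan-1-ol | C=CCC/C=C/C=C\CCCCCC[C@@H]1CC[C@@H]([C@H](O)CCCO[Si](C)(C)C(C)(C)C)O1
F3 | step 14 | (1R)-4-[(tert-butyldimethylsilyl)oxy]-1-[(2S,5R)-5-[(7Z,9E)-tetradeca-7,9,13-trien-1-yl]oxolan-2-yl]butyl trifluoromethanesulfonate | C=CCC/C=C/C=C\CCCCCC[C@@H]1CC[C@@H]([C@H](OS(=O)(=O)C(F)(F)F)CCCO[Si](C)(C)C(C)(C)C)O1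
F4 | step 14 | tert-butyl{[(4S)-4-[(2-methoxypropan-2-yl)peroxy]-4-[(2S,5R)-5-[(7Z,9E)-tetradeca-7,9,13-trien-1-yl]oxolan-2-yl]butyl]oxy}dimethylsilane | C=CCC/C=C/C=C\CCCCCC[C@@H]1CC[C@@H]([C@@H](OOC(C)(C)OC)CCCO[Si](C)(C)C(C)(C)C)O1
F5 | step 14 | (4S)-4-[(2-methoxypropan-2-yl)peroxy]-4-[(2S,5R)-5-[(7Z,9E)-tetradeca-7,9,13-trien-1-yl]oxolan-2-yl]butan-1-ol | C=CCC/C=C/C=C\CCCCCC[C@@H]1CC[C@@H]([C@@H](OOC(C)(C)OC)CCCO)O1
F6 | step 14 | (4S)-4-[(2-methoxypropan-2-yl)peroxy]-4-[(2S,5R)-5-[(7Z,9E)-tetradeca-7,9,13-trien-1-yl]oxolan-2-yl]butanal | C=CCC/C=C/C=C\CCCCCC[C@@H]1CC[C@@H]([C@@H](OOC(C)(C)OC)CCC=O)O1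
F7 | step 16 | methyl 2-[(3R,6S)-6-[(2S,5R)-5-[(7Z,9E)-tetradeca-7,9,13-trien-1-yl]oxolan-2-yl]-1,2-dioxan-3-yl]acetate | C=CCC/C=C/C=C\CCCCCC[C@@H]1CC[C@@H]([C@@H]2CC[C@H](CC(=O)OC)OO2)O1
F8 | step 10 | (2S)-4-[(2R,3R)-3-(3,3-dimethoxypropyl)oxiran-2-yl]butane-1,2-diol | COC(OC)CC[C@H]1O[C@@H]1CC[C@H](O)CO
F9 | step 10 | [(2S,5S)-5-[(2R)-5-methoxyoxolan-2-yl]oxolan-2-yl]methanol | OC[C@@H]1CC[C@@H]([C@H]2CCC(OC)O2)O1
F10 | step 10 | [(2S,5S)-5-[(2R)-5-methoxyoxolan-2-yl]oxolan-2-yl]methyl trifluoromethanesulfonate | FC(F)(F)S(=O)(=O)OC[C@@H]1CC[C@@H]([C@H]2CCC(OC)O2)O1
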